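## Structural features

The target is a 1-aryl-2-benzylnaphthalene: ring A (C1–C4, C4a, C8a) and ring B (C4a–C8a) make up the naphthalene, ring C (4-hydroxy-2-methoxyphenyl, C1'–C6') is bound to C1 by a biaryl bond, and ring D (4-hydroxy-3-methoxyphenyl) hangs on C2 through one methylene. Ring A carries OH on C3 and H on C4; ring B carries OMe on C5, OH on C6, OMe on C7 and H on C8. There is no stereocentre, hence no adjacent stereocentres; the only stereogenic element is the C1–C1' axis, flanked by the C2 benzyl group, the peri C8–H and the C2' methoxyl, and the target is specified without an axial descriptor. The fragile groups are the four free phenols on very electron-rich rings (above all the C3 naphthol and the C6 phenol between two methoxyls), which call for masking until a final neutral deprotection. The real difficulty is the contiguous C1/C2/C3 substitution of ring A, i.e. a biaryl bond at the most crowded carbon next to a benzyl group, together with telling seven oxygens apart (O2' from O4', O6 from O5 and O7). The key step exploits the fact that ring C is a resorcinol with oxygen on C2' and C4' and its attachment at C1': the six ring carbons can be laid out as a chain C1'–C6' on the naphthalene C1 methylene, with ketones at C2' and C4' and an aldehyde at C6', and closed by a C1'–C6' aldol, so that the crowded C1–C1' bond exists as an ordinary benzylic bond before ring C does. A second feature serves ring A: C8a is para to O6, so a ring B arylacetyl tricarbonyl chain can be closed onto C8a by cyclodehydration, but only if O6 is a free phenol at that moment (an ether between two methoxyls is twisted out of conjugation) and only if the arylacetyl unit stems from substitution of 2,6-dimethoxyphenol at C3, not at the position para to its hydroxyl, which would lead to the 6,7,8-oxygenated isomer.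

## Logic of the disconnections

21 ⇒ 20. The four O–CH2Ph bonds (on O3, O6, O4' and the ring D oxygen) are cut. All phenols are released together under neutral hydrogenolysis, so the air-sensitive tetraphenol appears only at the end. The demand is that nothing else in 20 is reducible under these conditions; the diarylmethane and the naphthalene are not.

20 ⇒ 19 ⇒ 18. The O2'–CH3 bond and then the O4'–benzyl bond are cut. This traces the only differentiated pair of ring C oxygens back to a free resorcinol. The forward steps must tell the two hydroxyls apart, which rests on the shielding of O2' by the orthogonal naphthalene and the C2 benzyl group.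

18 ⇒ 17 ⇒ 16. The C1'–C6' bond of ring C is cut (key disconnection). The hindered biaryl disappears and ring C becomes an open 2,4-dioxo chain with a masked aldehyde on the C1 methylene. The forward step must close carbon on carbon (C1' on C6') and not oxygen on carbon. Two points are set right here: the closure is 6-(enolendo)-exo-trig, since both enolate carbons lie in the new ring, and oxygen closure to a pyranone is the acid-side pathway, which hydroxide reverses, whereas aromatization is irreversible.

16 ⇒ 14 + 15. The C2'–C3' bond is cut. This splits off the four-carbon acetal ketone and leaves a naphthylacetyl unit. The forward acylation must be faster than proton transfer from the benzylic amide α-position, which is why an N-methoxy-N-methylamide (less acidic than an ester, no over-addition) is the acyl donor.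

14 ⇒ 13 ⇒ 12. The amide C–N bond is exchanged for the ester, and the O3– and O6–benzyl bonds are cut. This is pure functional-group bookkeeping; the demand is O- rather than C-alkylation of the naphthol.

12 ⇒ 11 ⇒ 10. The C1–C8a bond of ring A is cut, and O6 is traced back to its methoxymethyl ether. The naphthalene reduces to an acyclic 3,5-dioxo ester on ring B. The forward cyclodehydration needs ring B to be nucleophilic at C8a, hence the free phenol generated in the same flask, and it must outrun lactonization of the ester and attack by ring D.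

10 ⇒ 7 + 9. The C2–CH2 bond to ring D is cut. Ring D is removed as a benzylic bromide. The forward alkylation must occur on the carbon between the two ketones and on carbon rather than oxygen.

9 ⇒ 8. The C–Br bond is exchanged for C–OH, which reaches a catalogue benzylic alcohol.

7 ⇒ 5 + 6. The C2–C3 bond is cut. The chain falls into the ring B arylacetyl donor and the dianion of the acetoacetate, whose terminal carbon is the nucleophile; the demand is acylation at the terminal and not the central carbon, which the dianion secures.

5 ⇒ 4 ⇒ 3 ⇒ 2 ⇒ 1. The amide is taken back to the ester, the C4a–C4 bond (aryl–CH2) to an aryl bromide and a zinc ester enolate, the C–Br bond to C–H, and the methoxymethyl ether to the phenol. Capping the hydroxyl of 1 before bromination is what steers substitution to C3 (ortho and para to the methoxyls) and so fixes the 5,6,7-oxygenation pattern.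

## Other disconnections considered

Alternative 1: The cut is C2–C3 of ring A, in keto ester A1, where ring B carries the acetic ester (C4, C3) and a benzhydryl-type C1 that bears ring C and the CH2–CO–ring D chain. In the forward step a base (NaH or KOt-Bu, THF) forms the aryl ketone enolate at C2, which acylates the ester carbonyl C3 (Dieckmann-type Claisen condensation, 6-(enolexo)-exo-trig) to give the enolized aroyl dihydronaphthalenol A2, racemic at C1.
- In its favour: the C1–C1' bond is again made at an sp3 carbon (equal to the chosen plan on this point). Ring C enters with O2' and O4' already differentiated, which is better than the chosen plan, where two steps are spent on that. The ring closure is driven by a stabilized β-dicarbonyl enolate and has no oxygen-closure competitor, so its mechanism is at least as secure as the chosen aldol.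
- Against it here: A2 is at the wrong oxidation level twice. The aroyl carbonyl must be reduced to the C2 methylene beside three benzyl ethers and an enolized dicarbonyl, and ring A must be dehydrogenated on an oxidation-prone, electron-rich substrate. A1 also needs a ring B with the acetic ester ortho to the benzhydryl carbon, whose regiocontrolled assembly is no shorter than the polyketide chain.
- Comparison: equal or better on structure and mechanism, worse on redox and step economy after the key step.

Alternative 2: The cuts are C1–C2 and C2–C3: C2 is removed from ring A, leaving the silyl enol ether A3 of a 1-aryl-2-indanone; the C2–CH2 bond to ring D is a further, later cut. In the forward step dibromocarbene (CHBr3, KOt-Bu) cyclopropanates the enol ether double bond, and the dibromocyclopropane opens with loss of bromide and of the silyl group to give bromonaphthol A4.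
- In its favour: it is short, it places bromine exactly on C2 and the hydroxyl on C3, and ring C is differentiated from the start. On step count it is potentially better than the chosen plan.
- Against it here: the ring D methylene must then be attached by cross-coupling at a carbon flanked by the C1 aryl group and O3, which brings back the hindered coupling that the chosen plan avoids. The unsymmetrical ring B makes the two α-carbons of the indanone inequivalent, so the arylation that brings in ring C needs regiocontrol. Free dibromocarbene must add to a hindered tetrasubstituted enol ether beside three electron-rich arenes.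
- Comparison: better on step economy, worse on steric and regiochemical risk; the chosen plan needs no metal-mediated bond at C1 or C2.

Alternative 3: The cut is the C3=C4 bond, in triene A5, which holds a vinyl group on ring B and a 2-siloxyvinyl group across a tetrasubstituted C1=C2 alkene. In the forward step a ruthenium alkylidene (second-generation Hoveyda–Grubbs catalyst, toluene, about 80 °C) joins the two terminal alkenes with loss of ethylene and closes ring A directly as the aromatic silyl ether A6.
- In its favour: neutral conditions, no polyanion equilibria and no oxygen-closure competitor, which is better than the chosen key step on chemoselectivity. The product arrives at the right oxidation level with every oxygen differentiated, including O3.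
- Against it here: the difficulty moves into A5, whose C1=C2 alkene is tetrasubstituted, carries two different aryl groups on C1 and must have ring B cis to the siloxyvinyl group. One metathesis partner is an electron-rich 1,1-disubstituted enol ether, which initiates and turns over slowly.
- Comparison: equal or better in the key step itself, but the route to A5 is expected to be longer and less certain than the route to 16, so the chosen plan keeps the advantage on overall step economy.

Key step: step 12

Remarks on the chemistry: the C1–C1' axis is formed without control (racemic if rotation is slow), as the target carries no axial descriptor. Compound 8 is taken as a catalogue compound; from vanillin it would cost two more steps (O-benzylation, NaBH4 reduction).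

## Route

Step 1
Reactants: 1 2,6-dimethoxyphenol
Product: 2 1,3-dimethoxy-2-(methoxymethoxy)benzene
Conditions: NaH, MOMCl, DMF, 0 °C to rt
Reagents that add atoms: chloromethyl methyl ether, COCCl
Why: Williamson-type O-alkylation of the hindered phenoxide; capping the hydroxyl removes its para-directing power so that the next substitution goes ortho/para to the methoxyls, and the acetal can later be removed by acid in the ring-closing flask.

Step 2
Reactants: 2 1,3-dimethoxy-2-(methoxymethoxy)benzene
Product: 3 1-bromo-2,4-dimethoxy-3-(methoxymethoxy)benzene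
Conditions: NBS (1.0 equiv), MeCN, 0 °C to rt
Reagents that add atoms: N-bromosuccinimide, O=C1CCC(=O)N1Br
Why: Electrophilic aromatic bromination; in a 1,2,3-trioxygenated benzene the position ortho to one terminal methoxyl and para to the other is the reactive one, and acid-free NBS spares the MOM ether.

Step 3
Reactants: 3 1-bromo-2,4-dimethoxy-3-(methoxymethoxy)benzene
Product: 4 ethyl 2-[2,4-dimethoxy-3-(methoxymethoxy)phenyl]acetate
Conditions: BrZnCH2CO2Et (0.5 M in THF, 1.5 equiv), Pd2(dba)3 (2 mol%), XPhos (8 mol%), THF, 60 °C
Reagents that add atoms: bromo(2-ethoxy-2-oxoethyl)zinc, CCOC(=O)C[Zn]Br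
Why: Negishi coupling of a Reformatsky reagent with an aryl bromide; zerovalent palladium with a bulky biarylphosphine inserts into the electron-rich ortho-substituted C–Br bond, and the neutral zinc enolate tolerates the MOM ether.

Step 4
Reactants: 4 ethyl 2-[2,4-dimethoxy-3-(methoxymethoxy)phenyl]acetate
Product: 5 2-[2,4-dimethoxy-3-(methoxymethoxy)phenyl]-N-methoxy-N-methylacetamide
Conditions: MeNHOMe·HCl (1.5 equiv), i-PrMgCl (3 equiv), THF, −20 to 0 °C
Reagents that add atoms: N,O-dimethylhydroxylamine hydrochloride, CNOC.Cl
Why: Weinreb amide formation by aminolysis of the ester with the magnesium amide; the amide has a less acidic α-CH2 than the ester and cannot be over-acylated, both of which the dianion step needs.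

Step 5
Reactants: 5 2-[2,4-dimethoxy-3-(methoxymethoxy)phenyl]-N-methoxy-N-methylacetamide; 6 methyl acetoacetate
Product: 7 methyl 6-[2,4-dimethoxy-3-(methoxymethoxy)phenyl]-3,5-dioxohexanoate
Conditions: 6 (2.2 equiv), LiN(i-Pr)2 (4.4 equiv), THF, 0 °C; then 5, −78 to 0 °C; AcOH quench
Reagents that add atoms: none
Why: γ-Acylation of a β-keto ester dianion: the terminal carbanion adds to the Weinreb amide and the chelated tetrahedral adduct persists until the quench, so the acidic product is never exposed to the dianion.

Step 6
Reactants: 8 [4-(benzyloxy)-3-methoxyphenyl]methanol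
Product: 9 1-(benzyloxy)-4-(bromomethyl)-2-methoxybenzene
Conditions: PBr3 (0.4 equiv), CH2Cl2, 0 °C; used without storage
Reagents that add atoms: phosphorus tribromide, BrP(Br)Br
Why: Standard conversion of a benzylic alcohol to the bromide by bromide displacement on the phosphite ester; the aryl benzyl ether is inert at 0 °C.

Step 7
Reactants: 7 methyl 6-[2,4-dimethoxy-3-(methoxymethoxy)phenyl]-3,5-dioxohexanoate; 9 1-(benzyloxy)-4-(bromomethyl)-2-methoxybenzene
Product: 10 methyl 4-[4-(benzyloxy)-3-methoxybenzyl]-6-[2,4-dimethoxy-3-(methoxymethoxy)phenyl]-3,5-dioxohexanoate (racemic at C4, enolizable)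
Conditions: 9 (1.0 equiv), K2CO3 (1.1 equiv), acetone, 0 °C to rt
Reagents that add atoms: none
Why: C-Alkylation of a β-diketone monoanion: the carbon between the two ketones is the most acidic site of the 3,5-dioxo ester and the soft benzylic bromide reacts at carbon, with one equivalent of halide limiting double alkylation. The new stereocentre is racemic and is erased in step 8.

Step 8
Reactants: 10 methyl 4-[4-(benzyloxy)-3-methoxybenzyl]-6-[2,4-dimethoxy-3-(methoxymethoxy)phenyl]-3,5-dioxohexanoate
Product: 12 methyl 2-{2-[4-(benzyloxy)-3-methoxybenzyl]-3,6-dihydroxy-5,7-dimethoxynaphthalen-1-yl}acetate, via MOM-free phenol 11 (not isolated)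
Conditions: TFA–CH2Cl2 (1:4), H2O (5 equiv), Ar, 0 °C to rt
Reagents that add atoms: none
Why: Acid first cleaves the MOM acetal; the freed phenol is para to the future C8a, which then attacks the protonated C1 ketone (Bradsher-type cyclodehydration, six-membered closure), and loss of water with enolization of the C3 ketone gives the naphthalene. Only the C1 carbonyl is reachable through a six-membered ring, and the para hydroxyl makes ring B far more nucleophilic than ring D, whose attack would close a five-membered ring.

Step 9
Reactants: 12 methyl 2-{2-[4-(benzyloxy)-3-methoxybenzyl]-3,6-dihydroxy-5,7-dimethoxynaphthalen-1-yl}acetate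
Product: 13 methyl 2-{3,6-bis(benzyloxy)-2-[4-(benzyloxy)-3-methoxybenzyl]-5,7-dimethoxynaphthalen-1-yl}acetate
Conditions: BnBr (2.5 equiv), K2CO3 (3 equiv), DMF, Ar, rt to 40 °C
Reagents that add atoms: benzyl bromide, BrCc1ccccc1
Why: Williamson O-benzylation of both phenols; the polar solvent favours O- over C-alkylation of the naphthoxide and K2CO3 is too weak to deprotonate the ester α-carbon.

Step 10
Reactants: 13 methyl 2-{3,6-bis(benzyloxy)-2-[4-(benzyloxy)-3-methoxybenzyl]-5,7-dimethoxynaphthalen-1-yl}acetate
Product: 14 2-{3,6-bis(benzyloxy)-2-[4-(benzyloxy)-3-methoxybenzyl]-5,7-dimethoxynaphthalen-1-yl}-N-methoxy-N-methylacetamide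
Conditions: MeNHOMe·HCl (3 equiv), i-PrMgCl (6 equiv), THF, −10 °C to rt
Reagents that add atoms: N,O-dimethylhydroxylamine hydrochloride, CNOC.Cl
Why: Weinreb amide formation as in step 4; the carbonyl is one carbon away from the crowded C1 and remains accessible.

Step 11
Reactants: 14 2-{3,6-bis(benzyloxy)-2-[4-(benzyloxy)-3-methoxybenzyl]-5,7-dimethoxynaphthalen-1-yl}-N-methoxy-N-methylacetamide; 15 4,4-dimethoxybutan-2-one
Product: 16 1-{3,6-bis(benzyloxy)-2-[4-(benzyloxy)-3-methoxybenzyl]-5,7-dimethoxynaphthalen-1-yl}-6,6-dimethoxyhexane-2,4-dione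
Conditions: 15 (3 equiv), LiN(i-Pr)2 (3 equiv), THF, −78 °C; then 14, −78 to −20 °C; AcOH quench
Reagents that add atoms: none
Why: Claisen-type acylation of the kinetic methyl enolate of 15 by the Weinreb amide; the chelated adduct prevents double addition and releases the β-diketone on quench. Excess enolate at low temperature offsets proton transfer from the benzylic α-position of 14 and β-elimination of methoxide from the enolate.

Step 12
Reactants: 16 1-{3,6-bis(benzyloxy)-2-[4-(benzyloxy)-3-methoxybenzyl]-5,7-dimethoxynaphthalen-1-yl}-6,6-dimethoxyhexane-2,4-dione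
Product: 18 4-{3,6-bis(benzyloxy)-2-[4-(benzyloxy)-3-methoxybenzyl]-5,7-dimethoxynaphthalen-1-yl}benzene-1,3-diol, via diketo aldehyde 17 (not isolated)
Conditions: 1 M aq. HCl–THF (1:4), rt; then degassed 2 M aq. KOH, MeOH, Ar, about 0.02 M, rt to 45 °C; then 1 M HCl to pH 4
Reagents that add atoms: none
Why: Aqueous acid hydrolyses the dimethyl acetal to the aldehyde 17, a 1,3,5-tricarbonyl chain that exists as enol tautomers and may close reversibly through oxygen. In hydroxide the chain is a set of rapidly exchanging enolates, and the member with enolate character at C1'–C2' and a free C6' formyl group undergoes intramolecular aldol addition of C1' to C6', a 6-(enolendo)-exo-trig closure that forms ring C. E1cB loss of water across C1'–C6' and enolization of the C2' and C4' carbonyls then give the resorcinol, and this aromatization is irreversible and drains every preceding equilibrium. The closest known reaction type is the biomimetic base-mediated aldol aromatization of 1,3,5-tricarbonyl compounds (triketones or ring-opened 4-pyranones) to resorcinols. No stereocentre is formed; the C1–C1' axis arises without control. Carbon selectivity is secured by ring size, because C3' and C5' could reach C6' only through rings of four atoms or fewer. Selectivity over oxygen closure is secured by reversibility, because hydroxide reopens the pyranone by addition at C6' whereas the resorcinol cannot revert. Dilution disfavours intermolecular aldol reaction and exclusion of air protects the electron-rich phenoxide.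

Step 13
Reactants: 18 4-{3,6-bis(benzyloxy)-2-[4-(benzyloxy)-3-methoxybenzyl]-5,7-dimethoxynaphthalen-1-yl}benzene-1,3-diol
Product: 19 5-(benzyloxy)-2-{3,6-bis(benzyloxy)-2-[4-(benzyloxy)-3-methoxybenzyl]-5,7-dimethoxynaphthalen-1-yl}phenol
Conditions: BnBr (1.05 equiv), K2CO3 (1.2 equiv), acetone, 0 °C to rt
Reagents that add atoms: benzyl bromide, BrCc1ccccc1
Why: Site-selective Williamson etherification: the C4' hydroxyl is open, whereas the C2' hydroxyl lies under the orthogonal naphthalene and the C2 benzyl group, so one equivalent of halide at low temperature should go to O4'.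

Step 14
Reactants: 19 5-(benzyloxy)-2-{3,6-bis(benzyloxy)-2-[4-(benzyloxy)-3-methoxybenzyl]-5,7-dimethoxynaphthalen-1-yl}phenol
Product: 20 3,6-bis(benzyloxy)-1-[4-(benzyloxy)-2-methoxyphenyl]-2-[4-(benzyloxy)-3-methoxybenzyl]-5,7-dimethoxynaphthalene
Conditions: MeI (5 equiv), K2CO3 (3 equiv), DMF, 45 °C
Reagents that add atoms: iodomethane, CI
Why: Williamson O-methylation of the one remaining, hindered phenol; the small electrophile in excess and a polar solvent overcome the shielding and no other nucleophilic site is left.

Step 15
Reactants: 20 3,6-bis(benzyloxy)-1-[4-(benzyloxy)-2-methoxyphenyl]-2-[4-(benzyloxy)-3-methoxybenzyl]-5,7-dimethoxynaphthalene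
Product: 21 1-(4-hydroxy-2-methoxyphenyl)-2-(4-hydroxy-3-methoxybenzyl)-5,7-dimethoxynaphthalene-3,6-diol (CNP0000246.0)
Conditions: H2 (1 atm), 10% Pd/C, EtOAc–MeOH, rt; work-up under Ar
Reagents that add atoms: none
Why: Catalytic hydrogenolysis of the four aryl benzyl ethers; methyl ethers, the diarylmethane C–C bonds and the naphthalene are untouched at one atmosphere, and neutral conditions suit the oxidation-prone tetraphenol.

## Compound list

1 | 2,6-dimethoxyphenol | COc1cccc(OC)c1O | starting material
2 | 1,3-dimethoxy-2-(methoxymethoxy)benzene | COCOc1c(OC)cccc1OC | intermediate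
3 | 1-bromo-2,4-dimethoxy-3-(methoxymethoxy)benzene | COCOc1c(OC)ccc(Br)c1OC | intermediate
4 | ethyl 2-[2,4-dimethoxy-3-(methoxymethoxy)phenyl]acetate | CCOC(=O)Cc1ccc(OC)c(OCOC)c1OC | intermediate
5 | 2-[2,4-dimethoxy-3-(methoxymethoxy)phenyl]-N-methoxy-N-methylacetamide | CON(C)C(=O)Cc1ccc(OC)c(OCOC)c1OC | intermediate
6 | methyl acetoacetate | COC(=O)CC(C)=O | starting material
7 | methyl 6-[2,4-dimethoxy-3-(methoxymethoxy)phenyl]-3,5-dioxohexanoate | COC(=O)CC(=O)CC(=O)Cc1ccc(OC)c(OCOC)c1OC | intermediate
8 | [4-(benzyloxy)-3-methoxyphenyl]methanol | COc1cc(CO)ccc1OCc1ccccc1 | starting material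
9 | 1-(benzyloxy)-4-(bromomethyl)-2-methoxybenzene | COc1cc(CBr)ccc1OCc1ccccc1 | intermediate
10 | methyl 4-[4-(benzyloxy)-3-methoxybenzyl]-6-[2,4-dimethoxy-3-(methoxymethoxy)phenyl]-3,5-dioxohexanoate (racemic, enolizable) | COC(=O)CC(=O)C(Cc1ccc(OCc2ccccc2)c(OC)c1)C(=O)Cc1ccc(OC)c(OCOC)c1OC | intermediate
11 | methyl 4-[4-(benzyloxy)-3-methoxybenzyl]-6-(3-hydroxy-2,4-dimethoxyphenyl)-3,5-dioxohexanoate (racemic, enolizable) | COC(=O)CC(=O)C(Cc1ccc(OCc2ccccc2)c(OC)c1)C(=O)Cc1ccc(OC)c(O)c1OC | intermediate (not isolated)
12 | methyl 2-{2-[4-(benzyloxy)-3-methoxybenzyl]-3,6-dihydroxy-5,7-dimethoxynaphthalen-1-yl}acetate | COC(=O)Cc1c(Cc2ccc(OCc3ccccc3)c(OC)c2)c(O)cc2c(OC)c(O)c(OC)cc12 | intermediate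
13 | methyl 2-{3,6-bis(benzyloxy)-2-[4-(benzyloxy)-3-methoxybenzyl]-5,7-dimethoxynaphthalen-1-yl}acetate | COC(=O)Cc1c(Cc2ccc(OCc3ccccc3)c(OC)c2)c(OCc2ccccc2)cc2c(OC)c(OCc3ccccc3)c(OC)cc12 | intermediate
14 | 2-{3,6-bis(benzyloxy)-2-[4-(benzyloxy)-3-methoxybenzyl]-5,7-dimethoxynaphthalen-1-yl}-N-methoxy-N-methylacetamide | CON(C)C(=O)Cc1c(Cc2ccc(OCc3ccccc3)c(OC)c2)c(OCc2ccccc2)cc2c(OC)c(OCc3ccccc3)c(OC)cc12 | intermediate
15 | 4,4-dimethoxybutan-2-one | COC(OC)CC(C)=O | starting material
16 | 1-{3,6-bis(benzyloxy)-2-[4-(benzyloxy)-3-methoxybenzyl]-5,7-dimethoxynaphthalen-1-yl}-6,6-dimethoxyhexane-2,4-dione | COC(OC)CC(=O)CC(=O)Cc1c(Cc2ccc(OCc3ccccc3)c(OC)c2)c(OCc2ccccc2)cc2c(OC)c(OCc3ccccc3)c(OC)cc12 | intermediate (key-step precursor)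
17 | 6-{3,6-bis(benzyloxy)-2-[4-(benzyloxy)-3-methoxybenzyl]-5,7-dimethoxynaphthalen-1-yl}-3,5-dioxohexanal | O=CCC(=O)CC(=O)Cc1c(Cc2ccc(OCc3ccccc3)c(OC)c2)c(OCc2ccccc2)cc2c(OC)c(OCc3ccccc3)c(OC)cc12 | intermediate (not isolated)
18 | 4-{3,6-bis(benzyloxy)-2-[4-(benzyloxy)-3-methoxybenzyl]-5,7-dimethoxynaphthalen-1-yl}benzene-1,3-diol | Oc1ccc(-c2c(Cc3ccc(OCc4ccccc4)c(OC)c3)c(OCc3ccccc3)cc3c(OC)c(OCc4ccccc4)c(OC)cc23)c(O)c1 | intermediate (key-step product)
19 | 5-(benzyloxy)-2-{3,6-bis(benzyloxy)-2-[4-(benzyloxy)-3-methoxybenzyl]-5,7-dimethoxynaphthalen-1-yl}phenol | Oc1cc(OCc2ccccc2)ccc1-c1c(Cc2ccc(OCc3ccccc3)c(OC)c2)c(OCc2ccccc2)cc2c(OC)c(OCc3ccccc3)c(OC)cc12 | intermediate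
20 | 3,6-bis(benzyloxy)-1-[4-(benzyloxy)-2-methoxyphenyl]-2-[4-(benzyloxy)-3-methoxybenzyl]-5,7-dimethoxynaphthalene | COc1cc(OCc2ccccc2)ccc1-c1c(Cc2ccc(OCc3ccccc3)c(OC)c2)c(OCc2ccccc2)cc2c(OC)c(OCc3ccccc3)c(OC)cc12 | intermediate
21 | 1-(4-hydroxy-2-methoxyphenyl)-2-(4-hydroxy-3-methoxybenzyl)-5,7-dimethoxynaphthalene-3,6-diol (CNP0000246.0) | COc1cc(Cc2c(O)cc3c(OC)c(O)c(OC)cc3c2-c2ccc(O)cc2OC)ccc1O | target

## Step count and least certain steps

Total: 15 steps. Longest linear sequence: 14 steps (steps 1–5 and 7–15); step 6 is a one-step side branch.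

Step 12 (key step). During the acid stage oxygen closure competes. In the base stage the formyl group is largely tied up as its enolate while C1' is the least acidic and most hindered carbanion site, so ring closure may be slow enough for retro-Claisen cleavage of the chain and intermolecular condensation to take over. Fallback: set out from 16, drive the oxygen closure to completion on purpose with TFA in CH2Cl2 and isolate 2-({3,6-bis(benzyloxy)-2-[4-(benzyloxy)-3-methoxybenzyl]-5,7-dimethoxynaphthalen-1-yl}methyl)-4H-pyran-4-one F1 as a stable, purifiable masked tricarbonyl. F1 is then opened with KOH in degassed aqueous methanol (hydroxide addition at C6'), which releases the chain only under the conditions of the aldol aromatization, and the route is rejoined at 18.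

Step 8. Ring closure may go through the wrong pair of atoms, namely lactonization of the ester onto the enolized diketone or attack by ring D. The formaldehyde equivalent released from the MOM group may substitute the electron-rich naphthol, and the ring D benzyl ether may be partly lost in acid. Fallback: carry the side chain through the ring closure as the amide, which cannot lactonize readily and makes step 10 unnecessary. Set out from 5 and the dianion (LiN(i-Pr)2, 2 equiv) of N-methoxy-N-methyl-3-oxobutanamide F2 to give 6-[2,4-dimethoxy-3-(methoxymethoxy)phenyl]-N-methoxy-N-methyl-3,5-dioxohexanamide F3. Alkylate F3 with 9 (K2CO3, acetone) to 4-[4-(benzyloxy)-3-methoxybenzyl]-6-[2,4-dimethoxy-3-(methoxymethoxy)phenyl]-N-methoxy-N-methyl-3,5-dioxohexanamide F4. Close F4 with aqueous HCl in THF, where formaldehyde is kept as its hydrate, to 2-{2-[4-(benzyloxy)-3-methoxybenzyl]-3,6-dihydroxy-5,7-dimethoxynaphthalen-1-yl}-N-methoxy-N-methylacetamide F5, and benzylate both phenols (BnBr, K2CO3, DMF) to rejoin the route at 14.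

Step 7. Alkylation may occur on oxygen, on the methylene next to the ester, or twice. Fallback: fix the regiochemistry by construction by reversing the order of bond formation. Set out from 6, alkylate its dianion with 9 at the terminal carbon to methyl 5-[4-(benzyloxy)-3-methoxyphenyl]-3-oxopentanoate F6, form the dianion of F6 and acylate it with 5 at the benzyl-bearing carbon, which rejoins the route at 10.

Step 11. Proton transfer from the benzylic α-position of the amide to the enolate, or loss of methoxide from the enolate on warming, may outpace acylation. Fallback: replace acylation by aldol addition and oxidation. Set out from 14 and reduce it with i-Bu2AlH at −78 °C to 2-{3,6-bis(benzyloxy)-2-[4-(benzyloxy)-3-methoxybenzyl]-5,7-dimethoxynaphthalen-1-yl}acetaldehyde F7. Add the lithium enolate of 15 at −78 °C to give racemic 1-{3,6-bis(benzyloxy)-2-[4-(benzyloxy)-3-methoxybenzyl]-5,7-dimethoxynaphthalen-1-yl}-2-hydroxy-6,6-dimethoxyhexan-4-one F8, and oxidize F8 with Dess–Martin periodinane (NaHCO3 buffer), which rejoins the route at 16.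

Step 13. Site selectivity between the two ring C hydroxyls may be incomplete, with alkylation at O2' or at both oxygens. Fallback: use a bulky silyl group, which discriminates more sharply than a benzyl group. Set out from 18 and silylate with i-Pr3SiCl and imidazole to 2-{3,6-bis(benzyloxy)-2-[4-(benzyloxy)-3-methoxybenzyl]-5,7-dimethoxynaphthalen-1-yl}-5-[tri(propan-2-yl)silyloxy]phenol F9. Methylate (MeI, K2CO3, acetone) to {4-{3,6-bis(benzyloxy)-2-[4-(benzyloxy)-3-methoxybenzyl]-5,7-dimethoxynaphthalen-1-yl}-3-methoxyphenoxy}tri(propan-2-yl)silane F10. Remove the silyl group with Bu4NF to 4-{3,6-bis(benzyloxy)-2-[4-(benzyloxy)-3-methoxybenzyl]-5,7-dimethoxynaphthalen-1-yl}-3-methoxyphenol F11, and hydrogenolyse (H2, Pd/C), which reaches 21 directly at the cost of one extra step.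

## Further compounds

F1 | step 12 | 2-({3,6-bis(benzyloxy)-2-[4-(benzyloxy)-3-methoxybenzyl]-5,7-dimethoxynaphthalen-1-yl}methyl)-4H-pyran-4-one | O=c1ccoc(Cc2c(Cc3ccc(OCc4ccccc4)c(OC)c3)c(OCc3ccccc3)cc3c(OC)c(OCc4ccccc4)c(OC)cc23)c1
F2 | step 8 | N-methoxy-N-methyl-3-oxobutanamide | CC(=O)CC(=O)N(C)OC
F3 | step 8 | 6-[2,4-dimethoxy-3-(methoxymethoxy)phenyl]-N-methoxy-N-methyl-3,5-dioxohexanamide | CON(C)C(=O)CC(=O)CC(=O)Cc1ccc(OC)c(OCOC)c1OC
F4 | step 8 | 4-[4-(benzyloxy)-3-methoxybenzyl]-6-[2,4-dimethoxy-3-(methoxymethoxy)phenyl]-N-methoxy-N-methyl-3,5-dioxohexanamide (racemic, enolizable) | CON(C)C(=O)CC(=O)C(Cc1ccc(OCc2ccccc2)c(OC)c1)C(=O)Cc1ccc(OC)c(OCOC)c1OC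
F5 | step 8 | 2-{2-[4-(benzyloxy)-3-methoxybenzyl]-3,6-dihydroxy-5,7-dimethoxynaphthalen-1-yl}-N-methoxy-N-methylacetamide | CON(C)C(=O)Cc1c(Cc2ccc(OCc3ccccc3)c(OC)c2)c(O)cc2c(OC)c(O)c(OC)cc12
F6 | step 7 | methyl 5-[4-(benzyloxy)-3-methoxyphenyl]-3-oxopentanoate | COC(=O)CC(=O)CCc1ccc(OCc2ccccc2)c(OC)c1
F7 | step 11 | 2-{3,6-bis(benzyloxy)-2-[4-(benzyloxy)-3-methoxybenzyl]-5,7-dimethoxynaphthalen-1-yl}acetaldehyde | O=CCc1c(Cc2ccc(OCc3ccccc3)c(OC)c2)c(OCc2ccccc2)cc2c(OC)c(OCc3ccccc3)c(OC)cc12
F8 | step 11 | 1-{3,6-bis(benzyloxy)-2-[4-(benzyloxy)-3-methoxybenzyl]-5,7-dimethoxynaphthalen-1-yl}-2-hydroxy-6,6-dimethoxyhexan-4-one (racemic) | COC(OC)CC(=O)CC(O)Cc1c(Cc2ccc(OCc3ccccc3)c(OC)c2)c(OCc2ccccc2)cc2c(OC)c(OCc3ccccc3)c(OC)cc12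
F9 | step 13 | 2-{3,6-bis(benzyloxy)-2-[4-(benzyloxy)-3-methoxybenzyl]-5,7-dimethoxynaphthalen-1-yl}-5-[tri(propan-2-yl)silyloxy]phenol | CC(C)[Si](Oc1ccc(-c2c(Cc3ccc(OCc4ccccc4)c(OC)c3)c(OCc3ccccc3)cc3c(OC)c(OCc4ccccc4)c(OC)cc23)c(O)c1)(C(C)C)C(C)C
F10 | step 13 | {4-{3,6-bis(benzyloxy)-2-[4-(benzyloxy)-3-methoxybenzyl]-5,7-dimethoxynaphthalen-1-yl}-3-methoxyphenoxy}tri(propan-2-yl)silane | CC(C)[Si](Oc1ccc(-c2c(Cc3ccc(OCc4ccccc4)c(OC)c3)c(OCc3ccccc3)cc3c(OC)c(OCc4ccccc4)c(OC)cc23)c(OC)c1)(C(C)C)C(C)C
F11 | step 13 | 4-{3,6-bis(benzyloxy)-2-[4-(benzyloxy)-3-methoxybenzyl]-5,7-dimethoxynaphthalen-1-yl}-3-methoxyphenol | Oc1ccc(-c2c(Cc3ccc(OCc4ccccc4)c(OC)c3)c(OCc3ccccc3)cc3c(OC)c(OCc4ccccc4)c(OC)cc23)c(OC)c1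
A1 | alternative 1 | methyl 2-{3-(benzyloxy)-6-[1-(4-(benzyloxy)-2-methoxyphenyl)-3-(4-(benzyloxy)-3-methoxyphenyl)-3-oxopropyl]-2,4-dimethoxyphenyl}acetate (racemic) | COC(=O)Cc1c(OC)c(OCc2ccccc2)c(OC)cc1C(CC(=O)c1ccc(OCc2ccccc2)c(OC)c1)c1ccc(OCc2ccccc2)cc1OC
A2 | alternative 1 | racemic [6-benzyloxy-1-(4-benzyloxy-2-methoxyphenyl)-3-hydroxy-5,7-dimethoxy-1,4-dihydronaphthalen-2-yl](4-benzyloxy-3-methoxyphenyl)methanone | O=C(C1=C(O)Cc2c(OC)c(OCc3ccccc3)c(OC)cc2C1c1ccc(OCc2ccccc2)cc1OC)c1ccc(OCc2ccccc2)c(OC)c1
A3 | alternative 2 | {[6-(benzyloxy)-3-[4-(benzyloxy)-2-methoxyphenyl]-5,7-dimethoxy-1H-inden-2-yl]oxy}(tert-butyl)dimethylsilane | CC(C)(C)[Si](C)(C)OC1=C(c2ccc(OCc3ccccc3)cc2OC)c2cc(OC)c(OCc3ccccc3)c(OC)c2C1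
A4 | alternative 2 | 1-(4-benzyloxy-2-methoxyphenyl)-6-benzyloxy-2-bromo-5,7-dimethoxynaphthalen-3-ol | Oc1cc2c(OC)c(OCc3ccccc3)c(OC)cc2c(-c2ccc(OCc3ccccc3)cc2OC)c1Br
A5 | alternative 3 | tert-butyl({(3E)-4-[4-(benzyloxy)-2-ethenyl-3,5-dimethoxyphenyl]-4-[4-(benzyloxy)-2-methoxyphenyl]-3-[4-(benzyloxy)-3-methoxybenzyl]buta-1,3-dien-2-yl}oxy)dimethylsilane (ring B cis to the siloxyvinyl group) | C=Cc1c(OC)c(OCc2ccccc2)c(OC)cc1/C(c1ccc(OCc2ccccc2)cc1OC)=C(/Cc1ccc(OCc2ccccc2)c(OC)c1)C(=C)O[Si](C)(C)C(C)(C)C
A6 | alternative 3 | tert-butyl({6-(benzyloxy)-1-[4-(benzyloxy)-2-methoxyphenyl]-2-[4-(benzyloxy)-3-methoxybenzyl]-5,7-dimethoxynaphthalen-3-yl}oxy)dimethylsilane | CC(C)(C)[Si](C)(C)Oc1cc2c(OC)c(OCc3ccccc3)c(OC)cc2c(-c2ccc(OCc3ccccc3)cc2OC)c1Cc1ccc(OCc2ccccc2)c(OC)c1
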